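**Assumption:** the SMILES is read as drawn, giving an all-cis oxolane (2R,3R,4R), a trans inner dihydrobenzofuran (2R,3S) and a trans outer dihydrobenzofuran (2S,3R). 4-(Bromomethyl)furan-2(5H)-one and both antipodes of each chiral ligand are taken as purchasable.

## Retrosynthetic overview
1. The target comes from global hydride reduction (three CO2Me to CH2OH, two pivalates removed) of an all-cis oxolane triester. That triester comes from face-selective hydrogenation of a 2-aryl-4-benzyl-4,5-dihydrofuran-3-carboxylate, in which C4 controls C2 and C3.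
2. The dihydrofuran comes from the acyl-lactone rearrangement of an α-aroyl-β-benzyl-butyrolactone, assembled from an aryl bromide, CO and the α-acid of an (R)-β-benzyl lactone.
3. The aryl bromide (rings B, C and D with both dihydrobenzofurans) comes from one twofold oxidative ring contraction of a C2–C6'-linked biflavanone, by a 1,2-shift of the ring-fusion aryl carbon from C4 to C3.
4. The biflavanone comes from two enantiocomplementary Pd-catalysed conjugate additions of arylboronic acids to a single chromone.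
5. All four arenes come from catechol, and the lactone carbons from 4-(bromomethyl)furan-2(5H)-one. Ring order: two pyranones, both contracted to dihydrobenzofurans, then the oxolane last.

## Route

Step 1
Reactants: 1 catechol
Product: 2 2-methoxyphenol (guaiacol)
Conditions: MeI (1.0 equiv), K2CO3, acetone, reflux
Reagents that add atoms: iodomethane CI
Why: Williamson ether synthesis; with one equivalent of MeI the mono-ether dominates, and leftover catechol and veratrole are removed by extraction and distillation.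

Step 2
Reactants: 2 2-methoxyphenol
Product: 3 4-bromo-2-methoxyphenol
Conditions: NBS, MeCN, 0 °C
Reagents that add atoms: N-bromosuccinimide O=C1CCC(=O)N1Br
Why: Electrophilic aromatic bromination, in which the free OH directs para in MeCN; the bromine later serves both as a para block and as a coupling handle.

Step 3
Reactants: 3 4-bromo-2-methoxyphenol
Product: 4 4-bromo-2-methoxyphenyl pivalate
Conditions: PivCl, Et3N, DMAP (cat.), CH2Cl2, 0 °C to rt
Reagents that add atoms: pivaloyl chloride CC(C)(C)C(=O)Cl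
Why: O-acylation; the pivalate makes rings A and D less electron-rich (safe toward trivalent iodine, poor migrating group) and is removed in the final hydride step without a separate deprotection.

Step 4
Reactants: 4 4-bromo-2-methoxyphenyl pivalate
Product: 5 [3-methoxy-4-(pivaloyloxy)phenyl]boronic acid
Conditions: B2(OH)4, Pd(OAc)2/XPhos (cat.), KOAc, EtOH, 80 °C
Reagents that add atoms: tetrahydroxydiboron OB(O)B(O)O
Why: Miyaura-type borylation with tetrahydroxydiboron gives the free boronic acid directly, and this one compound serves as both ring D and ring A.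

Step 5
Reactants: 3 4-bromo-2-methoxyphenol
Product: 6 4-bromo-2-iodo-6-methoxyphenol
Conditions: I2, KI, NaHCO3, H2O/MeOH, rt
Reagents that add atoms: iodine II
Why: Electrophilic iodination through the phenolate, which directs only ortho and para; para is blocked, so iodine enters the single free ortho position.

Step 6
Reactants: 6 4-bromo-2-iodo-6-methoxyphenol
Product: 9 6-bromo-8-methoxy-4H-chromen-4-one, via silyl ynone 7 (not isolated), via diethylamino enone 8 (not isolated)
Conditions: HC≡CSiMe3, CO (1 atm), PdCl2(PPh3)2 (cat.), Et2NH, 60 °C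
Reagents that add atoms: carbon monoxide [C-]#[O+]; ethynyltrimethylsilane C#C[Si](C)(C)C
Why: Carbonylative Sonogashira annulation; only the C–I bond reacts, Et2NH adds to ynone 7 with loss of silicon to give 8, and the ortho phenol then displaces the amine by addition–elimination to close the pyranone.

Step 7
Reactants: 5 [3-methoxy-4-(pivaloyloxy)phenyl]boronic acid; 9 6-bromo-8-methoxy-4H-chromen-4-one
Product: 10 (2S)-6-bromo-8-methoxy-2-[3-methoxy-4-(pivaloyloxy)phenyl]chroman-4-one
Conditions: Pd(OCOCF3)2 (5 mol %), (R)-t-BuPyOx (6 mol %), NH4PF6, H2O (5 equiv), ClCH2CH2Cl, 60 °C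
Reagents that add atoms: none
Why: Base-free asymmetric conjugate addition of an arylboronic acid to a chromone; the cycle stays at divalent palladium so C–Br is untouched, and the R ligand sets 2S (by analogy with cyclic enones, where the S ligand attacks the face that corresponds to 2R here).

Step 8
Reactants: 10 (2S)-6-bromo-8-methoxy-2-[3-methoxy-4-(pivaloyloxy)phenyl]chroman-4-one
Product: 11 {(2S)-8-methoxy-2-[3-methoxy-4-(pivaloyloxy)phenyl]-4-oxochroman-6-yl}boronic acid
Conditions: B2(OH)4, Pd(OAc)2/XPhos (cat.), KOAc, EtOH, 60 °C, short time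
Reagents that add atoms: tetrahydroxydiboron OB(O)B(O)O
Why: Miyaura-type borylation; the weak carboxylate base, lower temperature and short contact time keep the retro-oxa-Michael opening that would racemise C2 negligible.

Step 9
Reactants: 11 flavanone boronic acid; 9 6-bromo-8-methoxy-4H-chromen-4-one
Product: 12 (2R)-6-bromo-8-methoxy-2-{(2S)-8-methoxy-2-[3-methoxy-4-(pivaloyloxy)phenyl]-4-oxochroman-6-yl}chroman-4-one
Conditions: Pd(OCOCF3)2 (5 mol %), (S)-t-BuPyOx (6 mol %), NH4PF6, H2O (5 equiv), ClCH2CH2Cl, 60 °C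
Reagents that add atoms: none
Why: The same asymmetric conjugate addition with the antipodal ligand sets the new centre 2R under catalyst control, since the remote 2S centre has no influence.

Step 10
Reactants: 12 biflavanone
Product: 14 methyl (2R,3R)-5-bromo-7-methoxy-2-{(2S,3S)-7-methoxy-3-(methoxycarbonyl)-2-[3-methoxy-4-(pivaloyloxy)phenyl]-2,3-dihydro-1-benzofuran-5-yl}-2,3-dihydro-1-benzofuran-3-carboxylate, via bis(methyl enol ether) 13 (not isolated)
Conditions: PhI(OAc)2 (2.4 equiv), H2SO4, HC(OMe)3, rt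
Reagents that add atoms: trimethyl orthoformate COC(OC)OC; water O
Why: Proposed new method: a twofold oxidative ring contraction on a C2–C6'-linked biflavanone, a substrate class on which this chemistry has not been shown; HC(OMe)3/H+ turns each ketone into its methyl enol ether (13), PhI(OAc)2 places trivalent iodine on C3 anti to the equatorial 2-aryl group, methanol closes C4 to a ketal, and the ring-fusion carbon C4a, antiperiplanar to the equatorial C3–I bond, shifts 1,2 from C4 to C3 with inversion and loss of PhI, so each pyranone contracts to a dihydrofuran, C4 leaves the ring as CO2Me and each new C3 is set trans to its untouched C2 (2R gives 2R,3R; 2S gives 2S,3S), while the acyloxy group on ring D and the still-acylated ring C hold back the competing 2-to-3 aryl shift; closest known reaction type: PhI(OAc)2- or Tl(NO3)3-mediated ring contraction of single flavanones to methyl trans-2-aryl-2,3-dihydrobenzofuran-3-carboxylates.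

Step 11
Reactants: 5 [3-methoxy-4-(pivaloyloxy)phenyl]boronic acid; 15 4-(bromomethyl)furan-2(5H)-one
Product: 16 4-[3-methoxy-4-(pivaloyloxy)benzyl]furan-2(5H)-one
Conditions: Pd(PPh3)4 (cat.), K2CO3, THF/H2O, 50 °C
Reagents that add atoms: none
Why: Suzuki–Miyaura coupling with an allylic bromide; aryl transfer to the unhindered CH2 end of the allyl–palladium species keeps the butenolide conjugated.

Step 12
Reactants: 16 4-[3-methoxy-4-(pivaloyloxy)benzyl]furan-2(5H)-one
Product: 17 (4R)-4-[3-methoxy-4-(pivaloyloxy)benzyl]dihydrofuran-2(3H)-one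
Conditions: H2 (50 bar), [Rh(nbd)2]BF4/ZhaoPhos (1 mol %, antipode giving 4R), CH2Cl2, rt
Reagents that add atoms: none
Why: Rh-catalysed asymmetric hydrogenation of a β-substituted butenolide sets C4 as R under ligand control, with the ligand hand confirmed by rotation against the known (R)-4-benzyl lactone series.

Step 13
Reactants: 17 (4R)-lactone
Product: 18 (3S,4R)-4-[3-methoxy-4-(pivaloyloxy)benzyl]-2-oxotetrahydrofuran-3-carboxylic acid
Conditions: LiN(SiMe3)2, THF, −78 °C; CO2; cold dil. HCl
Reagents that add atoms: carbon dioxide O=C=O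
Why: Enolate carboxylation of a γ-lactone; CO2 enters trans to the C4 arm, and this labile C3 centre is erased later, so its configuration does not matter.

Step 14
Reactants: 14 bis(dihydrobenzofuran) bromide; 18 lactone acid
Product: 20 methyl (4R)-2-(BCD-yl)-4-[3-methoxy-4-(pivaloyloxy)benzyl]-4,5-dihydrofuran-3-carboxylate (BCD-yl = 14 without Br), via aroyl lactone 19 (not isolated)
Conditions: CO (1 atm), Pd(dba)2/Xantphos (cat.), MgCl2, Et3N, THF, 70 °C; then HCl/MeOH, 50 °C
Reagents that add atoms: carbon monoxide [C-]#[O+]; methanol CO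
Why: Carbonylative decarboxylative Claisen-type acylation of the magnesium enolate of a malonic half-acid gives 19 under base too weak to open the dihydrobenzofuran esters, and methanolic HCl then drives the acyl-lactone rearrangement (lactone methanolysis, hemiketal formation, dehydration) to the conjugated dihydrofuran with C4 untouched.

Step 15
Reactants: 20 dihydrofuran triester
Product: 21 methyl (2R,3S,4R)-2-(BCD-yl)-4-[3-methoxy-4-(pivaloyloxy)benzyl]tetrahydrofuran-3-carboxylate
Conditions: H2 (30 bar), Pd/C, solid NaHCO3, EtOAc, rt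
Reagents that add atoms: none
Why: Heterogeneous syn-hydrogenation; the flat alkene binds the metal through the face bearing C4–H, away from the arylmethyl arm, so both new hydrogens arrive cis to C4–H and the aryl, ester and arylmethyl groups end up all-cis.

Step 16
Reactants: 21 all-cis oxolane triester
Product: 22 target
Conditions: LiAlH4, THF, 0 °C; Na2SO4·10H2O quench, neutral work-up
Reagents that add atoms: none
Why: LiAlH4 ester reduction converts three CO2Me groups to CH2OH and cleaves both pivalates in one operation; it is faster than α-epimerisation, and the acid-free work-up protects the benzylic C2 of the all-cis oxolane.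

## Compound list
1 | catechol | Oc1ccccc1O | starting material
2 | 2-methoxyphenol | COc1ccccc1O | intermediate
3 | 4-bromo-2-methoxyphenol | COc1cc(Br)ccc1O | intermediate
4 | 4-bromo-2-methoxyphenyl pivalate | COc1cc(Br)ccc1OC(=O)C(C)(C)C | intermediate
5 | [3-methoxy-4-(pivaloyloxy)phenyl]boronic acid | COc1cc(B(O)O)ccc1OC(=O)C(C)(C)C | intermediate
6 | 4-bromo-2-iodo-6-methoxyphenol | COc1cc(Br)cc(I)c1O | intermediate
7 | 1-(5-bromo-2-hydroxy-3-methoxyphenyl)-3-(trimethylsilyl)prop-2-yn-1-one | COc1cc(Br)cc(C(=O)C#C[Si](C)(C)C)c1O | intermediate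
8 | (E)-1-(5-bromo-2-hydroxy-3-methoxyphenyl)-3-(diethylamino)prop-2-en-1-one | CCN(CC)/C=C/C(=O)c1cc(Br)cc(OC)c1O | intermediate
9 | 6-bromo-8-methoxy-4H-chromen-4-one | COc1cc(Br)cc2C(=O)C=COc12 | intermediate
10 | (2S)-6-bromo-8-methoxy-2-[3-methoxy-4-(pivaloyloxy)phenyl]chroman-4-one | O=C1C[C@H](Oc2c1cc(Br)cc2OC)c1ccc(OC(=O)C(C)(C)C)c(OC)c1 | intermediate
11 | {(2S)-8-methoxy-2-[3-methoxy-4-(pivaloyloxy)phenyl]-4-oxochroman-6-yl}boronic acid | O=C1C[C@H](Oc2c1cc(B(O)O)cc2OC)c1ccc(OC(=O)C(C)(C)C)c(OC)c1 | intermediate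
12 | (2R)-6-bromo-8-methoxy-2-{(2S)-8-methoxy-2-[3-methoxy-4-(pivaloyloxy)phenyl]-4-oxochroman-6-yl}chroman-4-one | O=C1C[C@@H](Oc2c1cc(Br)cc2OC)c1cc(OC)c2O[C@@H](CC(=O)c2c1)c1ccc(OC(=O)C(C)(C)C)c(OC)c1 | intermediate
13 | bis(4-methoxy-2H-chromene), the bis(methyl enol ether) of 12 (2R and 2'S unchanged) | COC1=C[C@@H](Oc2c1cc(Br)cc2OC)c1cc(OC)c2O[C@@H](C=C(OC)c2c1)c1ccc(OC(=O)C(C)(C)C)c(OC)c1 | intermediate
14 | methyl (2R,3R)-5-bromo-7-methoxy-2-{(2S,3S)-7-methoxy-3-(methoxycarbonyl)-2-[3-methoxy-4-(pivaloyloxy)phenyl]-2,3-dihydro-1-benzofuran-5-yl}-2,3-dihydro-1-benzofuran-3-carboxylate (both rings trans) | Brc1cc(OC)c2c(c1)[C@@H](C(=O)OC)[C@H](c1cc(OC)c3c(c1)[C@H](C(=O)OC)[C@@H](c1ccc(OC(=O)C(C)(C)C)c(OC)c1)O3)O2 | intermediate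
15 | 4-(bromomethyl)furan-2(5H)-one | O=C1C=C(CBr)CO1 | starting material
16 | 4-[3-methoxy-4-(pivaloyloxy)benzyl]furan-2(5H)-one | COc1cc(CC2=CC(=O)OC2)ccc1OC(=O)C(C)(C)C | intermediate
17 | (4R)-4-[3-methoxy-4-(pivaloyloxy)benzyl]dihydrofuran-2(3H)-one | COc1cc(C[C@H]2COC(=O)C2)ccc1OC(=O)C(C)(C)C | intermediate
18 | (3S,4R)-4-[3-methoxy-4-(pivaloyloxy)benzyl]-2-oxotetrahydrofuran-3-carboxylic acid (trans) | COc1cc(C[C@H]2COC(=O)[C@@H]2C(=O)O)ccc1OC(=O)C(C)(C)C | intermediate
19 | (3S,4R)-3-(BCD-carbonyl)-4-[3-methoxy-4-(pivaloyloxy)benzyl]dihydrofuran-2(3H)-one (BCD = aryl residue of 14, bonded at the former C–Br carbon) | COc1cc(C[C@H]2COC(=O)[C@@H]2C(=O)c2cc(OC)c3c(c2)[C@@H](C(=O)OC)[C@H](c2cc(OC)c4c(c2)[C@H](C(=O)OC)[C@@H](c2ccc(OC(=O)C(C)(C)C)c(OC)c2)O4)O3)ccc1OC(=O)C(C)(C)C | intermediate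
20 | methyl (4R)-2-(BCD-yl)-4-[3-methoxy-4-(pivaloyloxy)benzyl]-4,5-dihydrofuran-3-carboxylate | COc1cc(C[C@H]2COC(=C2C(=O)OC)c2cc(OC)c3c(c2)[C@@H](C(=O)OC)[C@H](c2cc(OC)c4c(c2)[C@H](C(=O)OC)[C@@H](c2ccc(OC(=O)C(C)(C)C)c(OC)c2)O4)O3)ccc1OC(=O)C(C)(C)C | intermediate
21 | methyl (2R,3S,4R)-2-(BCD-yl)-4-[3-methoxy-4-(pivaloyloxy)benzyl]tetrahydrofuran-3-carboxylate (all-cis) | COc1cc(C[C@H]2CO[C@@H](c3cc(OC)c4c(c3)[C@@H](C(=O)OC)[C@H](c3cc(OC)c5c(c3)[C@H](C(=O)OC)[C@@H](c3ccc(OC(=O)C(C)(C)C)c(OC)c3)O5)O4)[C@H]2C(=O)OC)ccc1OC(=O)C(C)(C)C | intermediate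
22 | (2R,3R,4R)-3-(hydroxymethyl)-4-(4-hydroxy-3-methoxybenzyl)oxolane carrying at C2 a (2R,3S)-3-(hydroxymethyl)-7-methoxy-2,3-dihydro-1-benzofuran-5-yl group, whose own C2 bears a (2S,3R)-2-(4-hydroxy-3-methoxyphenyl)-3-(hydroxymethyl)-7-methoxy-2,3-dihydro-1-benzofuran-5-yl group | COc1cc(C[C@H]2CO[C@@H](c3cc(OC)c4c(c3)[C@@H](CO)[C@H](c3cc(OC)c5c(c3)[C@H](CO)[C@@H](c3ccc(O)c(OC)c3)O5)O4)[C@H]2CO)ccc1O | target

## Count and risks
Total steps: 16. Longest linear sequence: 11 (steps 1, 2, 3, 4, 7, 8, 9, 10, 14, 15, 16).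

**Step 10 (the proposed new step).**
- Risks: a 2-to-3 aryl shift giving isoflavone-type products, 3-methoxylation, dehydrogenation to the flavone, or a stalled second contraction.
- Fallback: it sets out from 10 and comes back at 14, using only the known contraction of a single flavanone.
- Treating 10 with PhI(OAc)2/H2SO4/HC(OMe)3 gives the trans ester bromide F1. Borylation with B2(OH)4 then gives the boronic acid F2.
- Conjugate addition of F2 to chromone 9 with Pd(OCOCF3)2/(S)-t-BuPyOx gives the flavanone F3, and a second single contraction gives 14.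
- This costs one extra step, and it also moves the borylation off the base-labile flavanone.

**Step 14.**
- Risks: the hindered tertiary magnesium enolate may decarboxylate before it meets the acyl–palladium species, or may O-acylate.
- Fallback: it sets out from 14 and 17 and comes back at 19, replacing carbonylation by the neutral thioester–boronic acid ketone synthesis (Liebeskind–Srogl coupling).
- Treating 14 with B2(OH)4, Pd(OAc)2/XPhos and KOAc gives the boronic acid F4. Treating 17 with LiN(SiMe3)2 and then S-ethyl chlorothioformate gives the thioester F5.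
- F4 and F5 with Pd2(dba)3, tri(2-furyl)phosphine and monovalent copper thiophene-2-carboxylate, Cu(O2CC4H3S), in THF at 50 °C give 19. This is isolated and taken to 20 with HCl/MeOH as before.

**Step 15.**
- Risks: the tetrasubstituted push–pull alkene may resist hydrogenation, or forcing conditions may cleave the benzylic C2–O bond.
- Fallback: it sets out from 20 and comes back at 22, swapping the order of the two reductions so that a different, more reactive alkene is hydrogenated.
- LiAlH4 in THF at 0 °C first converts 20 into the dihydrofuran pentaol F6, which is a plain electron-rich enol ether.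
- This takes up H2 (3 bar) over Rh/Al2O3 in EtOH with a trace of Et3N, again from the face opposite the C4 arm, and gives 22 directly.

## Further compounds
F1 | step 10 | methyl (2S,3S)-5-bromo-7-methoxy-2-[3-methoxy-4-(pivaloyloxy)phenyl]-2,3-dihydro-1-benzofuran-3-carboxylate | Brc1cc(OC)c2c(c1)[C@H](C(=O)OC)[C@@H](c1ccc(OC(=O)C(C)(C)C)c(OC)c1)O2
F2 | step 10 | {(2S,3S)-7-methoxy-3-(methoxycarbonyl)-2-[3-methoxy-4-(pivaloyloxy)phenyl]-2,3-dihydro-1-benzofuran-5-yl}boronic acid | OB(O)c1cc(OC)c2c(c1)[C@H](C(=O)OC)[C@@H](c1ccc(OC(=O)C(C)(C)C)c(OC)c1)O2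
F3 | step 10 | methyl (2S,3S)-5-[(2R)-6-bromo-8-methoxy-4-oxochroman-2-yl]-7-methoxy-2-[3-methoxy-4-(pivaloyloxy)phenyl]-2,3-dihydro-1-benzofuran-3-carboxylate | O=C1C[C@@H](Oc2c1cc(Br)cc2OC)c1cc(OC)c2c(c1)[C@H](C(=O)OC)[C@@H](c1ccc(OC(=O)C(C)(C)C)c(OC)c1)O2
F4 | step 14 | boronic acid of 14 (B(OH)2 in place of Br) | OB(O)c1cc(OC)c2c(c1)[C@@H](C(=O)OC)[C@H](c1cc(OC)c3c(c1)[C@H](C(=O)OC)[C@@H](c1ccc(OC(=O)C(C)(C)C)c(OC)c1)O3)O2
F5 | step 14 | S-ethyl (3R,4R)-4-[3-methoxy-4-(pivaloyloxy)benzyl]-2-oxotetrahydrofuran-3-carbothioate (trans) | COc1cc(C[C@H]2COC(=O)[C@@H]2C(=O)SCC)ccc1OC(=O)C(C)(C)C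
F6 | step 15 | 2,3-didehydro analogue of 22: (4R)-2-aryl-3-(hydroxymethyl)-4-(4-hydroxy-3-methoxybenzyl)-4,5-dihydrofuran with all esters reduced and both phenols free | COc1cc(C[C@H]2COC(=C2CO)c2cc(OC)c3c(c2)[C@@H](CO)[C@H](c2cc(OC)c4c(c2)[C@H](CO)[C@@H](c2ccc(O)c(OC)c2)O4)O3)ccc1O
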